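**Retrosynthetic overview**

1. Target 13 (2,5-cis oxolane, ring A) ⇒ exocyclic vinylogous ester 12; hydrogenation of C2=CH from the face anti to the C5 butyl group sets C2 last.
2. 12 ⇒ thionolactone 6 + α-diazoketone 9: the C2=CH bond is made by carbenoid/thiocarbonyl coupling with extrusion of N2 and of the sulfur atom (sulfide-contraction type).
3. Enabling feature: the β-alkoxy ketone array O1–C2–CH2–C(=O) on ring A. C2 carries the ring oxygen and lies 1,3 to the ketone carbonyl, so one oxidation level up it is a former thionolactone C=S carbon and the CH2 a former diazo carbon.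
4. 6 ⇒ lactone 5 ⇒ (R)-1,2-epoxyhexane 1 + diethyl malonate 2; 9 ⇒ pentadecanoyl chloride 7 + (trimethylsilyl)diazomethane 8.
5. Ring order: ring A is the only ring; it is closed first (lactonisation in step 1) and never opened again; C5 comes unchanged from the epoxide.

Key step: step 5

Remark: the stereodescriptors of the target SMILES correspond to the (2R,5R), 2,5-cis oxolane. Compound 12 is drawn as the E isomer, but either alkene geometry serves in step 6.

**Route**

Step 1
Reactants: 1 (R)-1,2-epoxyhexane; 2 diethyl malonate
Product: 4 ethyl (5R)-5-butyl-2-oxooxolane-3-carboxylate, via hydroxy diester 3 (not isolated)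
Conditions: NaOEt (1.05 equiv), EtOH, 0 °C to reflux; then AcOH
Reagents that add atoms: none
Why: Malonic ester alkylation with an epoxide: the malonate anion should open 1 by SN2 attack at the unsubstituted carbon and the alkoxide of 3 should lactonise onto one ester (5-exo-trig acyl substitution), while the C–O bond at the carbinol carbon is never broken, so the R configuration is carried over.

Step 2
Reactants: 4 ethyl (5R)-5-butyl-2-oxooxolane-3-carboxylate
Product: 5 (5R)-5-butyloxolan-2-one
Conditions: NaCl (cat.), H2O (2 equiv), DMSO, 150 °C
Reagents that add atoms: none
Why: Krapcho dealkoxycarbonylation of the α-ethoxycarbonyl lactone should remove the ester as ethanol and CO2 under neutral conditions, and C5 is not enolisable, so it stays R.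

Step 3
Reactants: 5 (5R)-5-butyloxolan-2-one
Product: 6 (5R)-5-butyloxolane-2-thione
Conditions: Lawesson's reagent (0.6 equiv), toluene, 110 °C
Reagents that add atoms: Lawesson's reagent, COc1ccc(cc1)P1(=S)SP(=S)(S1)c1ccc(OC)cc1
Why: Thionation of a γ-lactone carbonyl with Lawesson's reagent (Wittig-like oxygen/sulfur exchange through a four-membered P–S–C–O ring) is standard for butyrolactones and does not touch the remote stereocentre.

Step 4
Reactants: 7 pentadecanoyl chloride; 8 (trimethylsilyl)diazomethane
Product: 9 1-diazohexadecan-2-one
Conditions: 8 (1.5 equiv, hexane solution), THF/MeCN 1:1, 0 °C to rt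
Reagents that add atoms: none
Why: C-acylation of the silyl diazomethane by the acid chloride with loss of the silyl group as Me3SiCl (the first stage of an Arndt–Eistert sequence) should give the terminal α-diazoketone, with no stereocentre involved.

Step 5
Reactants: 6 (5R)-5-butyloxolane-2-thione; 9 1-diazohexadecan-2-one
Product: 12 (1E)-1-[(5R)-5-butyloxolan-2-ylidene]hexadecan-2-one, via thiocarbonyl ylide 10 (not isolated), via spiro thiirane 11 (not isolated)
Conditions: Rh2(OAc)4 (2 mol %), toluene, 80 °C, slow addition of 9 to 6 (1.3 equiv); then PPh3 (1.2 equiv), 80 °C
Reagents that add atoms: none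
Why: Rh2(OAc)4 should decompose 9 with loss of N2 to a catalyst-bound electrophilic carbenoid that is captured by the soft thiocarbonyl sulfur of 6 to give the keto-stabilised ylide 10, which closes to thiirane 11 and is desulfurised by PPh3 (as Ph3PS) to leave the exocyclic C2=CH bond joining the C8 and C16 fragments. The closest known reaction type is the carbenoid–thiocarbonyl coupling with sulfur extrusion (diazo variant of the Eschenmoser sulfide contraction, related to the Barton–Kellogg episulfide olefination), established for thiolactams and for γ-thionolactones with diazocarbonyl compounds. No ring of the target is closed here, since ring A is already present; the only ring closed is the transient thiirane, by conrotatory 4π-electrocyclisation of the ylide, and it is destroyed again on desulfurisation. No permanent stereocentre is created: the two thiirane centres vanish, the alkene geometry (E expected on dipole grounds) is erased in step 6, and C5 is neither enolisable nor ionisable and stays R. The selectivity needed is chemoselectivity for ylide formation over carbene dimerisation and 1,5 C–H insertion into the tetradecyl chain, secured by slow addition of 9 into an excess of the strongly nucleophilic C=S group; the position of the new double bond is fixed by where sulfur and N2 sat.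

Step 6
Reactants: 12 (1E)-1-[(5R)-5-butyloxolan-2-ylidene]hexadecan-2-one
Product: 13 1-[(2R,5R)-5-butyloxolan-2-yl]hexadecan-2-one
Conditions: H2 (1 atm), Rh/Al2O3 (5 wt % Rh), EtOAc, rt
Reagents that add atoms: none
Why: Heterogeneous syn-hydrogenation of the exocyclic enol-ether double bond of a 5-substituted 2-alkylidene oxolane should take place on the ring face opposite the C5 butyl group, so hydrogen is delivered to C2 anti to butyl and the side chain ends up cis (2R,5R), and Rh/Al2O3 is chosen because it should spare the ketone and the allylic-type C–O bond.

**Compound list**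

1 | (R)-1,2-epoxyhexane [(2R)-2-butyloxirane] | CCCC[C@@H]1CO1 | starting material
2 | diethyl malonate | CCOC(=O)CC(=O)OCC | starting material
3 | diethyl 2-[(2R)-2-hydroxyhexyl]propanedioate (present as its sodium alkoxide) | CCOC(=O)C(C[C@@H](CCCC)O)C(=O)OCC | intermediate
4 | ethyl (5R)-5-butyl-2-oxooxolane-3-carboxylate (mixture of epimers at C3) | CCOC(=O)C1C[C@@H](CCCC)OC1=O | intermediate
5 | (5R)-5-butyloxolan-2-one [(R)-γ-octalactone] | O=C1CC[C@@H](CCCC)O1 | intermediate
6 | (5R)-5-butyloxolane-2-thione | S=C1CC[C@@H](CCCC)O1 | intermediate
7 | pentadecanoyl chloride | CCCCCCCCCCCCCCC(=O)Cl | starting material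
8 | (trimethylsilyl)diazomethane | C[Si](C)(C)C=[N+]=[N-] | starting material
9 | 1-diazohexadecan-2-one | CCCCCCCCCCCCCCC(=O)C=[N+]=[N-] | intermediate
10 | thiocarbonyl ylide: [(5R)-5-butyloxolan-2-ylidene]sulfonium 2-oxohexadecan-1-ide | CCCCCCCCCCCCCCC(=O)[CH-][S+]=C1CC[C@@H](CCCC)O1 | intermediate
11 | 1-[(5R)-5-butyl-4-oxa-1-thiaspiro[2.4]heptan-2-yl]pentadecan-1-one (mixture of thiirane diastereomers) | CCCCCCCCCCCCCCC(=O)C1SC12CC[C@@H](CCCC)O2 | intermediate
12 | (1E)-1-[(5R)-5-butyloxolan-2-ylidene]hexadecan-2-one | CCCCCCCCCCCCCCC(=O)/C=C1\CC[C@@H](CCCC)O1 | intermediate
13 | 1-[(2R,5R)-5-butyloxolan-2-yl]hexadecan-2-one | CCCCCCCCCCCCCCC(=O)C[C@H]1CC[C@@H](CCCC)O1 | target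

**Step count and risks**

Total step count: 6. Longest linear sequence: 5 steps (steps 1, 2, 3, 5, 6); step 4 is a one-step side branch.

Steps most likely to fail:

Step 5. The catalyst may be slowed by sulfur coordination. The carbenoid may dimerise or insert into a C–H bond of its own chain before it meets the thiocarbonyl group. The ylide may undergo a proton shift to an S-alkyl ketene O,S-acetal instead of closing to the thiirane, or desulfurisation may stall. The fallback is a Claisen-type acylation that sets out from compound 5 and comes back at compound 12. Commercial hexadecan-2-one would be deprotonated on the methyl side with LiN(iPr)2 (2.1 equiv, THF, −78 °C). The kinetic enolate would be acylated by lactone 5 to give (5R)-5-hydroxytetracosane-8,10-dione F1, in equilibrium with its cyclic hemiketal. Cyclodehydration with TsOH (cat.) in refluxing toluene with removal of water should then give 12.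

Step 6. Facial discrimination may be incomplete, because the butyl group sits 1,3 across the ring oxygen from the reacting carbon. Slow over-reduction of the ketone may also compete. The fallback replaces substrate-controlled hydrogenation by a catalyst-controlled ring closure; it sets out from compounds 1 and 7 and comes back at compound 13. Epoxide 1 would be opened with CH2=CHCH2MgCl (THF, 0 °C) to (5R)-non-1-en-5-ol F2. Acid chloride 7 would be converted into heptadec-1-en-3-one F3 by Stille acylation with tributyl(vinyl)stannane and PdCl2(PPh3)2 (cat.). Cross-metathesis of F2 with F3 using the second-generation Hoveyda–Grubbs catalyst (CH2Cl2, 40 °C) should give (5R,8E)-5-hydroxytetracos-8-en-10-one F4. Intramolecular oxa-Michael addition of F4 under a bifunctional cinchona-alkaloid aminothiourea catalyst should close ring A and set C2, giving 13. The pseudoenantiomer of the catalyst that delivers the 2R configuration would have to be chosen by a small-scale test.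

Step 3. Thionation may stop at partial conversion, the thionolactone may decompose on prolonged heating, and separation from phosphorus by-products may be lossy. The fallback activates the lactone as an electrophile instead; it sets out from compound 5 and comes back at compound 6. O-Ethylation of 5 with Et3OBF4 (CH2Cl2, rt) should give (5R)-5-butyl-2-ethoxy-4,5-dihydro-3H-furan-1-ium tetrafluoroborate F5. Treatment with anhydrous NaSH (MeCN, 0 °C) should then add sulfur at C2 and expel ethanol to give 6.

**Further compounds**

F1 | step 5 | (5R)-5-hydroxytetracosane-8,10-dione | CCCCCCCCCCCCCCC(=O)CC(=O)CC[C@@H](CCCC)O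
F2 | step 6 | (5R)-non-1-en-5-ol | C=CCC[C@@H](CCCC)O
F3 | step 6 | heptadec-1-en-3-one | CCCCCCCCCCCCCCC(=O)C=C
F4 | step 6 | (5R,8E)-5-hydroxytetracos-8-en-10-one | CCCCCCCCCCCCCCC(=O)/C=C/CC[C@@H](CCCC)O
F5 | step 3 | (5R)-5-butyl-2-ethoxy-4,5-dihydro-3H-furan-1-ium tetrafluoroborate | CCOC1=[O+][C@H](CCCC)CC1.F[B-](F)(F)F
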